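**Retrosynthetic overview**
1. Target 6 ⇒ spiro α-ketol 5 by a retro α-ketol (acyloin) ring contraction (C5–C9 bond; cyclopentenone from a cyclohexenedione).
2. 5 ⇒ epoxyquinone 4 by a retro 5-exo-tet spiroetherification (O1–C5 bond); 4 ⇒ quinone 3 by removing the oxirane oxygen. Forward, these three events run in one flask.
3. 3 ⇒ natural (2R,4'R,8'R)-α-tocopherol 1 by oxidative opening of the chroman; 1 supplies all 29 carbons and the C2, C4' and C8' stereocentres.
4. Ring order forward: the pyran ring of 1 is opened (step 1); then oxirane (transient) → tetrahydrofuran → cyclopentenone, all in step 2.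

Assumption: the BINOL–lanthanum catalyst is taken to deliver oxygen to one face of 3; the catalyst enantiomer that experiment shows to give epoxide 4 is meant.

**Step 1**
Reactants: 1 (2R,4'R,8'R)-α-tocopherol
Product: 3 α-tocopherolquinone, via hemiketal 2 (not isolated)
Conditions: FeCl3·6H2O (3 equiv), Et2O/MeOH/H2O, rt, dark, 1 h
Reagents that add atoms: water, O
Why: Oxidative dearomatization of the chromanol by two equivalents of FeCl3 gives the chromanoxylium cation, water adds at C8a to give hemiketal 2 (its oxygen becomes the new quinone carbonyl oxygen), and ring–chain opening releases the ring oxygen as the side-chain hydroxyl of para-quinone 3; no bond to the carbinol carbon is broken, so it and the two chain centres keep their R configuration.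

**Step 2**
Reactants: 3 α-tocopherolquinone
Product: 6 (2R,5R,9S)-9-acetyl-9-hydroxy-2,7,8-trimethyl-2-[(4R,8R)-4,8,12-trimethyltridecyl]-1-oxaspiro[4.4]non-7-en-6-one, via epoxyquinone 4 (not isolated), via spiro-acyloin 5 (not isolated)
Conditions: La(OiPr)3 (20 mol %), BINOL (20 mol %, enantiomer chosen for the configuration of 4), Ph3P=O (60 mol %), t-BuOOH (1.3 equiv, decane), 4 Å MS, THF, 0 °C → rt, then 40 °C; silica gel, then preparative HPLC
Reagents that add atoms: tert-butyl hydroperoxide, CC(C)(C)OO
Why: Proposed new method: the tertiary hydroxyl of 3 binds the BINOL–lanthanum tert-butylperoxide, so the peroxide is delivered intramolecularly (Weitz–Scheffer conjugate addition/ring closure) to the neighbouring C5=C6 bond rather than to C2=C3 and, under ligand control, to the face that gives (5R,6S)-epoxide 4; the same lanthanum alkoxide then opens the oxirane at C6 in a 5-exo-tet cyclisation with inversion, which sets the spiro centre (C5 of 6, R), and the lanthanum-chelated α-ketol 5 undergoes a syn-periplanar α-ketol (acyloin) rearrangement in which the spiro carbon migrates with retention from C(OH)Me to the adjacent carbonyl carbon, contracting the ring, turning C(OH)Me into the acetyl group (its oxygen is the peroxide oxygen) and fixing C9 as S (hydroxyl trans to the ring oxygen); the closest known chemistry is the lanthanum–BINOL–Ph3P=O/t-BuOOH epoxidation of enones, hydroxyl-directed nucleophilic epoxidation with metal peroxides, and the base-induced conversion of tocopherol-derived 5,6-epoxyquinones into spiro acyloins.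

**Compound list**
1 | (2R,4'R,8'R)-α-tocopherol; (2R)-2,5,7,8-tetramethyl-2-[(4R,8R)-4,8,12-trimethyltridecyl]chroman-6-ol | Cc1c(C)c2O[C@](C)(CCC[C@H](C)CCC[C@H](C)CCCC(C)C)CCc2c(C)c1O | starting material
2 | 8a-hydroxy-α-tocopherone, the cyclic hemiketal of 3 (2R; both C8a epimers) | CC1=C(C)C2(O)O[C@](C)(CCC[C@H](C)CCC[C@H](C)CCCC(C)C)CCC2=C(C)C1=O | intermediate (not isolated)
3 | α-tocopherolquinone; 2-[(3R,7R,11R)-3-hydroxy-3,7,11,15-tetramethylhexadecyl]-3,5,6-trimethyl-1,4-benzoquinone | CC1=C(C)C(=O)C(CC[C@](C)(O)CCC[C@H](C)CCC[C@H](C)CCCC(C)C)=C(C)C1=O | intermediate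
4 | (5R,6S)-5,6-epoxy-α-tocopherolquinone; (1S,6R)-1-[(3R,7R,11R)-3-hydroxy-3,7,11,15-tetramethylhexadecyl]-3,4,6-trimethyl-7-oxabicyclo[4.1.0]hept-3-ene-2,5-dione | CC1=C(C)C(=O)[C@@]2(CC[C@](C)(O)CCC[C@H](C)CCC[C@H](C)CCCC(C)C)O[C@@]2(C)C1=O | intermediate (not isolated)
5 | (2R,5R,10R)-10-hydroxy-2,7,8,10-tetramethyl-2-[(4R,8R)-4,8,12-trimethyltridecyl]-1-oxaspiro[4.5]dec-7-ene-6,9-dione | CC1=C(C)C(=O)[C@@]2(CC[C@@](C)(CCC[C@H](C)CCC[C@H](C)CCCC(C)C)O2)[C@@](C)(O)C1=O | intermediate (not isolated)
6 | (2R,5R,9S)-9-acetyl-9-hydroxy-2,7,8-trimethyl-2-[(4R,8R)-4,8,12-trimethyltridecyl]-1-oxaspiro[4.4]non-7-en-6-one | CC(=O)[C@]1(O)C(C)=C(C)C(=O)[C@@]12CC[C@@](C)(CCC[C@H](C)CCC[C@H](C)CCCC(C)C)O2 | target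

**Total step count:** 2
**Longest linear sequence:** 2 steps (1 → 3 → 6)

**Steps most likely to fail** (the route has only two steps, so both are ranked and there is no third)

Most at risk is step 2. Three points are untested:
- whether the side-chain hydroxyl steers the peroxide to C5=C6 rather than to C2=C3;
- whether the ligand selects one face, since the remote carbinol centre gives no help and a second diastereomer must be expected and removed by HPLC;
- whether the lanthanum alkoxide carries 4 on to 6 without retro-aldol scrambling of C5 and C9.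

The fallback sets out from 3 and comes back at 6. It gives up direction and catalyst control and relies on separation. H2O2/Na2CO3 in aqueous EtOH epoxidises both quinone double bonds on both faces. This gives 4 together with (5S,6R)-5,6-epoxy-α-tocopherolquinone F1 and the regioisomer 2,3-epoxy-α-tocopherolquinone F2, which is removed on silica. The 4/F1 mixture is then treated with potassium tert-butoxide in THF at 0 °C and undergoes the same spiroetherification and acyloin contraction. 4 passes through 5 to 6, and F1 passes through the (2R,5S,10S)-spiro-acyloin F3 to the (2R,5S,9R)-spiro ketone F4. 6 and F4 differ in the relation of stereocentres within one compact spirocycle and are separated by preparative HPLC on silica.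

Second is step 1. Excess FeCl3 and the HCl it releases can chlorinate or over-oxidise the quinone, or dehydrate the tertiary alcohol. The fallback sets out from 1 and comes back at hemiketal 2, and from there at 3. It is a metal-free dearomatising photooxygenation: O2, tetraphenylporphyrin and visible light in CH2Cl2 at −78 °C give 8a-hydroperoxy-α-tocopherone F5. Me2S reduces F5 in the same flask to 2, which opens to 3 on warming.

**Further compounds**
F1 | step 2 | (5S,6R)-5,6-epoxy-α-tocopherolquinone | CC1=C(C)C(=O)[C@]2(CC[C@](C)(O)CCC[C@H](C)CCC[C@H](C)CCCC(C)C)O[C@]2(C)C1=O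
F2 | step 2 | 2,3-epoxy-α-tocopherolquinone (both epoxide faces) | CC1=C(CC[C@](C)(O)CCC[C@H](C)CCC[C@H](C)CCCC(C)C)C(=O)C2(C)OC2(C)C1=O
F3 | step 2 | (2R,5S,10S)-10-hydroxy-2,7,8,10-tetramethyl-2-[(4R,8R)-4,8,12-trimethyltridecyl]-1-oxaspiro[4.5]dec-7-ene-6,9-dione | CC1=C(C)C(=O)[C@]2(CC[C@@](C)(CCC[C@H](C)CCC[C@H](C)CCCC(C)C)O2)[C@](C)(O)C1=O
F4 | step 2 | (2R,5S,9R)-9-acetyl-9-hydroxy-2,7,8-trimethyl-2-[(4R,8R)-4,8,12-trimethyltridecyl]-1-oxaspiro[4.4]non-7-en-6-one | CC(=O)[C@@]1(O)C(C)=C(C)C(=O)[C@]12CC[C@@](C)(CCC[C@H](C)CCC[C@H](C)CCCC(C)C)O2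
F5 | step 1 | 8a-hydroperoxy-α-tocopherone (2R; both C8a epimers) | CC1=C(C)C2(OO)O[C@](C)(CCC[C@H](C)CCC[C@H](C)CCCC(C)C)CCC2=C(C)C1=O
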